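**Retrosynthetic overview**
- The plan rests on ring B (O1, C2, C3, C4, C4a, C8a). It is a 4-pyranone with a CH2 group on C2 that shares only the C4a–C8a bond with ring A, which is the substitution pattern of kojic acid (CH2OH on C2, an oxygen handle on C4a, a free CH at C8a).
- The last operations are a global O-dealkylation (three aryl methyl ethers and one benzyl ester), preceded by aromatisation of ring A: dehydrogenation across C8a/C6 first, loss of methanol from C7 second.
- The key disconnection cuts C8–C8a and C6–C7. It is a [4+2] cycloaddition of the diene C8a=C4a–C5=C6 (pyranone bond plus a 1-heptylvinyl group on C4a) with 1,1-dimethoxyethene.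
- The diene comes from two cross-couplings on kojic acid. C4a–C5 is made by Suzuki coupling of the 5-triflate, and CH2–aryl by Negishi coupling of the derived bromide with a ring C arylzinc.
- Ring order: ring B is bought, ring C is bought and carboxylated, and ring A is closed in step 9 and made aromatic in step 10.

Key step: step 9

**Remarks on the chemistry**
- The locants O1 and C2 to C8a are those of the chromone in the target and are used for the same atoms in all earlier compounds. O4 is the carbonyl oxygen.
- The target has no stereocentre. The only one in the route (C8a) is formed racemic and erased again.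
- The ring C carboxyl travels as a benzyl ester. A di-ortho-substituted methyl ester would need hot hydroxide, which would open ring B and decarboxylate the 2,4-dihydroxybenzoic acid.

**Step 1**
Reactants: 1 non-1-yne
Product: 3 2-(non-1-en-2-yl)-4,4,5,5-tetramethyl-1,3,2-dioxaborolane, via diisobutyl(non-1-en-2-yl)alane 2 (not isolated)
Conditions: i-Bu2AlH (1.3 equiv), NiCl2(dppp) (3 mol%; dppp = Ph2P(CH2)3PPh2), THF, 0 °C → rt; then MeOBpin (2 equiv), 0 °C → rt
Reagents that add atoms: 2-methoxy-4,4,5,5-tetramethyl-1,3,2-dioxaborolane (MeOBpin), COB1OC(C)(C)C(C)(C)O1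
Why: Nickel-catalysed α-selective (Markovnikov) hydroalumination of a terminal alkyl alkyne should put aluminium on the internal carbon, and aluminium-to-boron exchange then gives the 1,1-disubstituted alkenylboronate without moving the double bond.

**Step 2**
Reactants: 4 kojic acid
Product: 5 6-(hydroxymethyl)-4-oxo-4H-pyran-3-yl trifluoromethanesulfonate
Conditions: PhNTf2 (1.05 equiv), Et3N (1.5 equiv), MeCN, 0 °C → rt
Reagents that add atoms: N-phenylbis(trifluoromethanesulfonimide), O=S(=O)(N(c1ccccc1)S(=O)(=O)C(F)(F)F)C(F)(F)F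
Why: Chemoselective O-triflation, in which Et3N ionises only the acidic enolic 5-OH and the mild triflyl donor reacts with that oxyanion but not with the neutral primary alcohol, the selectivity known from phenol triflation beside aliphatic alcohols.

**Step 3**
Reactants: 5 6-(hydroxymethyl)-4-oxo-4H-pyran-3-yl trifluoromethanesulfonate; 3 2-(non-1-en-2-yl)-4,4,5,5-tetramethyl-1,3,2-dioxaborolane
Product: 6 2-(hydroxymethyl)-5-(non-1-en-2-yl)-4H-pyran-4-one
Conditions: Pd(PPh3)4 (5 mol%), K3PO4 (2 equiv), aqueous 1,4-dioxane, 70 °C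
Reagents that add atoms: none
Why: Suzuki–Miyaura coupling, in which the triflate on the electron-poor pyranone should add readily to zerovalent palladium (5-triflates of kojic acid derivatives are established partners) and the free alcohol is tolerated.

**Step 4**
Reactants: 6 2-(hydroxymethyl)-5-(non-1-en-2-yl)-4H-pyran-4-one
Product: 7 2-(bromomethyl)-5-(non-1-en-2-yl)-4H-pyran-4-one
Conditions: CBr4 (1.2 equiv), PPh3 (1.25 equiv), CH2Cl2, 0 °C
Reagents that add atoms: tetrabromomethane, BrC(Br)(Br)Br
Why: Appel reaction, which displaces the primary allylic-type alcohol through its alkoxyphosphonium salt under neutral conditions, so no HBr is present to add to the 1,1-disubstituted alkene.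

**Step 5**
Reactants: 8 1-bromo-3,5-dimethoxybenzene
Product: 10 2-bromo-4,6-dimethoxybenzaldehyde, via aryl iminium dichlorophosphate 9 (not isolated)
Conditions: POCl3 (1.5 equiv), DMF, 0 → 90 °C; then ice-water
Reagents that add atoms: N,N-dimethylformamide, CN(C)C=O; water, O
Why: Vilsmeier–Haack formylation, in which the chloroiminium ion attacks the position ortho to one methoxy group and para to the other (next to bromine) rather than the crowded position between the two methoxy groups, and water hydrolyses the iminium salt.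

**Step 6**
Reactants: 10 2-bromo-4,6-dimethoxybenzaldehyde
Product: 11 2-bromo-4,6-dimethoxybenzoic acid
Conditions: NaClO2, NaH2PO4, 2-methylbut-2-ene, t-BuOH/H2O, rt
Reagents that add atoms: sodium chlorite, [Na+].[O-]Cl=O
Why: Pinnick oxidation takes the aldehyde to the acid under buffered conditions, and the alkene traps hypochlorous acid so that the electron-rich ring is not chlorinated.

**Step 7**
Reactants: 11 2-bromo-4,6-dimethoxybenzoic acid
Product: 12 benzyl 2-bromo-4,6-dimethoxybenzoate
Conditions: BnBr (1.1 equiv), K2CO3 (1.5 equiv), DMF, rt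
Reagents that add atoms: benzyl bromide, BrCc1ccccc1
Why: SN2 O-alkylation of the carboxylate avoids attack at the hindered carbonyl carbon and installs an ester that can later be cleaved at its O-alkyl bond.

**Step 8**
Reactants: 12 benzyl 2-bromo-4,6-dimethoxybenzoate; 7 2-(bromomethyl)-5-(non-1-en-2-yl)-4H-pyran-4-one
Product: 15 benzyl 2,4-dimethoxy-6-{[5-(non-1-en-2-yl)-4-oxo-4H-pyran-2-yl]methyl}benzoate, via arylmagnesium chloride 13 (not isolated), via arylzinc chloride 14 (not isolated)
Conditions: 12 (1.3 equiv), i-PrMgCl·LiCl (1.35 equiv), THF, −20 °C; ZnCl2 (1.5 equiv), −20 °C → rt; then 7, Pd(OAc)2 (2 mol%), SPhos (4 mol%), THF, rt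
Reagents that add atoms: none
Why: Bromine–magnesium exchange assisted by the chelating ortho ester, transmetalation to zinc and Negishi coupling, in which the heterobenzylic bromide adds fast to zerovalent palladium and has no β-hydrogen, and the arylzinc tolerates ester, pyranone and diene.

**Step 9**
Reactants: 15 benzyl 2,4-dimethoxy-6-{[5-(non-1-en-2-yl)-4-oxo-4H-pyran-2-yl]methyl}benzoate; 16 1,1-dimethoxyethene
Product: 17 racemic benzyl 2-[(5-heptyl-7,7-dimethoxy-4-oxo-6,7,8,8a-tetrahydro-4H-chromen-2-yl)methyl]-4,6-dimethoxybenzoate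
Conditions: 16 (10 equiv), BHT (1 mol%), PhMe, base-washed sealed tube, 120 °C; volatiles removed in vacuo, crude 17 carried on
Reagents that add atoms: none
Why: Proposed new method: the nucleophilic CH2 carbon of 16 should add to C8a, the unsubstituted β-carbon of the pyranone enone, and the developing dienolate (O4–C4=C4a–C5=C6) should bond through its γ-carbon C6 to the dimethoxycarbenium carbon C7, either in one highly asynchronous inverse-demand [4+2] event or in two steps through the zwitterion, leaving the new alkene at C4a=C5. The closest known reaction type is the inverse-demand Diels–Alder reaction of 3-vinylchromones with enamines and ketene acetals; what is new is a monocyclic 5-alkenyl-4-pyranone with no acceptor on the alkene terminus. Ring A closes as a six-membered carbocycle by intermolecular [4+2] annulation across C8a and C6, which in the stepwise limit is a favoured 6-(enolendo)-exo-trig closure. C8a is the only new stereocentre and nothing chiral is present, so it forms as a racemate, which is harmless because step 10 makes it sp2. The step needs regio-, site- and periselectivity: the acceptor polarity of ring B pairs the acetal CH2 with C8a and so puts oxygen on C7 and not C6, C2 is blocked by its substituent and belongs to no diene, the oxadiene O4=C4–C4a=C8a is locked s-trans in ring B and cannot enter a hetero-Diels–Alder reaction, and a [2+2] closure at C4a would be reversible and drain into the six-membered ring. The substituents on both inner diene carbons (C4 on C4a, heptyl on C5) disfavour the s-trans conformer, and the excess of 16 consumes traces of acid and methanol, so the ketal and the O1–C8a bond of 17 should survive.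

**Step 10**
Reactants: 17 racemic benzyl 2-[(5-heptyl-7,7-dimethoxy-4-oxo-6,7,8,8a-tetrahydro-4H-chromen-2-yl)methyl]-4,6-dimethoxybenzoate
Product: 19 benzyl 2-[(5-heptyl-7-methoxy-4-oxo-4H-chromen-2-yl)methyl]-4,6-dimethoxybenzoate, via 7,8-dihydrochromone ketal 18 (not isolated)
Conditions: DDQ (1.3 equiv), 2,6-dichloropyridine (2 equiv), ClCH2CH2Cl, 60 °C; then TsOH·H2O (10 mol%), rt
Reagents that add atoms: none
Why: DDQ dehydrogenation by hydride abstraction, known for Diels–Alder adducts of vinylchromones and for allylic ethers, should remove the allylic, O1-activated C8a–H and then a C6 proton while the buffer keeps the ketal intact, so the 4-pyranone is restored (18) and C8a is already sp2 when acid is admitted to expel methanol from C7 (E1, loss of H8), which aromatises ring A without giving O1 a chance to leave and erases the stereocentre.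

**Step 11**
Reactants: 19 benzyl 2-[(5-heptyl-7-methoxy-4-oxo-4H-chromen-2-yl)methyl]-4,6-dimethoxybenzoate
Product: 21 siphulin (2-[(5-heptyl-7-hydroxy-4-oxo-4H-chromen-2-yl)methyl]-4,6-dihydroxybenzoic acid), via tetrakis(dibromoboryl) derivative 20 (not isolated)
Conditions: BBr3 (10 equiv), CH2Cl2, −78 °C → rt; then ice-water, 0 °C
Reagents that add atoms: none
Why: Lewis-acid O-dealkylation, in which BBr3 cleaves the three aryl methyl ethers and the benzyl ester by bromide attack at the O-alkyl carbons, frees the hindered carboxyl group without hydroxide (which would open ring B) and without heat (which would decarboxylate the product).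

**Compound list**
1 | non-1-yne | CCCCCCCC#C | starting material
2 | diisobutyl(non-1-en-2-yl)alane (formed in the flask) | CCCCCCCC(=C)[Al](CC(C)C)CC(C)C | intermediate
3 | 2-(non-1-en-2-yl)-4,4,5,5-tetramethyl-1,3,2-dioxaborolane | CCCCCCCC(=C)B1OC(C)(C)C(C)(C)O1 | intermediate
4 | kojic acid | OCc1cc(=O)c(O)co1 | starting material
5 | 6-(hydroxymethyl)-4-oxo-4H-pyran-3-yl trifluoromethanesulfonate | OCc1cc(=O)c(OS(=O)(=O)C(F)(F)F)co1 | intermediate
6 | 2-(hydroxymethyl)-5-(non-1-en-2-yl)-4H-pyran-4-one | CCCCCCCC(=C)c1coc(CO)cc1=O | intermediate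
7 | 2-(bromomethyl)-5-(non-1-en-2-yl)-4H-pyran-4-one | CCCCCCCC(=C)c1coc(CBr)cc1=O | intermediate
8 | 1-bromo-3,5-dimethoxybenzene | COc1cc(Br)cc(OC)c1 | starting material
9 | [(2-bromo-4,6-dimethoxyphenyl)methylidene]dimethylammonium dichlorophosphate (formed in the flask) | C[N+](C)=Cc1c(Br)cc(OC)cc1OC.[O-]P(=O)(Cl)Cl | intermediate
10 | 2-bromo-4,6-dimethoxybenzaldehyde | COc1cc(Br)c(C=O)c(OC)c1 | intermediate
11 | 2-bromo-4,6-dimethoxybenzoic acid | COc1cc(Br)c(C(=O)O)c(OC)c1 | intermediate
12 | benzyl 2-bromo-4,6-dimethoxybenzoate | COc1cc(Br)c(C(=O)OCc2ccccc2)c(OC)c1 | intermediate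
13 | [2-(benzyloxycarbonyl)-3,5-dimethoxyphenyl]magnesium chloride (formed in the flask) | COc1cc([Mg]Cl)c(C(=O)OCc2ccccc2)c(OC)c1 | intermediate
14 | [2-(benzyloxycarbonyl)-3,5-dimethoxyphenyl]zinc chloride (formed in the flask) | COc1cc([Zn]Cl)c(C(=O)OCc2ccccc2)c(OC)c1 | intermediate
15 | benzyl 2,4-dimethoxy-6-{[5-(non-1-en-2-yl)-4-oxo-4H-pyran-2-yl]methyl}benzoate | CCCCCCCC(=C)c1coc(Cc2cc(OC)cc(OC)c2C(=O)OCc3ccccc3)cc1=O | intermediate
16 | 1,1-dimethoxyethene | C=C(OC)OC | starting material
17 | racemic benzyl 2-[(5-heptyl-7,7-dimethoxy-4-oxo-6,7,8,8a-tetrahydro-4H-chromen-2-yl)methyl]-4,6-dimethoxybenzoate (one enantiomer drawn) | CCCCCCCC1=C2C(=O)C=C(Cc3cc(OC)cc(OC)c3C(=O)OCc4ccccc4)O[C@H]2CC(OC)(OC)C1 | intermediate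
18 | benzyl 2-[(5-heptyl-7,7-dimethoxy-4-oxo-7,8-dihydro-4H-chromen-2-yl)methyl]-4,6-dimethoxybenzoate (formed in the flask) | CCCCCCCC1=CC(OC)(OC)Cc2oc(Cc3cc(OC)cc(OC)c3C(=O)OCc4ccccc4)cc(=O)c21 | intermediate
19 | benzyl 2-[(5-heptyl-7-methoxy-4-oxo-4H-chromen-2-yl)methyl]-4,6-dimethoxybenzoate | CCCCCCCc1cc(OC)cc2oc(Cc3cc(OC)cc(OC)c3C(=O)OCc4ccccc4)cc(=O)c12 | intermediate
20 | fourfold O-dibromoboryl derivative of siphulin, simplest formulation (formed in the flask) | CCCCCCCc1cc(OB(Br)Br)cc2oc(Cc3cc(OB(Br)Br)cc(OB(Br)Br)c3C(=O)OB(Br)Br)cc(=O)c12 | intermediate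
21 | siphulin | CCCCCCCc1cc(O)cc2oc(Cc3cc(O)cc(O)c3C(=O)O)cc(=O)c12 | target

**Total step count:** 11.
**Longest linear sequence:** 7 steps. These are steps 2, 3, 4, 8, 9, 10, 11 from kojic acid. The branches from 1 (steps 1, 3, 4, 8, 9, 10, 11) and from 8 (steps 5 to 11) are equally long.

**Steps most likely to fail**

**Step 9.** The monocyclic pyranone diene may be too weak an acceptor, so that oligomerisation of the ketene acetal or slow decay of the diene outruns cycloaddition. The fallback uses known chemistry only, buys ring A and builds ring B classically. It sets out from arylzinc chloride 14 and comes back at 19.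
- Commercial 5-heptylresorcinol is C-acetylated (AcOH, BF3·OEt2, 90 °C, Friedel–Crafts acylation) to 1-(2-heptyl-4,6-dihydroxyphenyl)ethanone F1.
- The non-chelated hydroxyl is methylated (Me2SO4, K2CO3, acetone) to 1-(2-heptyl-6-hydroxy-4-methoxyphenyl)ethanone F2.
- Claisen condensation with diethyl oxalate (NaOEt, EtOH) gives ethyl 4-(2-heptyl-6-hydroxy-4-methoxyphenyl)-2,4-dioxobutanoate F3.
- HCl in EtOH cyclodehydrates F3 to ethyl 5-heptyl-7-methoxy-4-oxo-4H-chromene-2-carboxylate F4.
- NaBH4 (MeOH, 0 °C) reduces the activated ester to 5-heptyl-2-(hydroxymethyl)-7-methoxy-4H-chromen-4-one F5.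
- An Appel reaction gives 2-(bromomethyl)-5-heptyl-7-methoxy-4H-chromen-4-one F6.
- Negishi coupling of F6 with 14 under the catalyst of step 8 should give 19.

**Step 10.** Hydride abstraction at C8a may be slow because the allyl system carries the C4 acyl group. Premature loss of methanol from the ketal, followed by heterolysis or E1cB loss of O1 from C8a, would then aromatise ring A in a redox-neutral way with irreversible opening of ring B. The fallback carries the C7 oxygen as a cyclic ketal. Its opening is reversible, so dehydrogenation can be forced before any aromatisation is possible. It sets out from 15 and comes back at 21.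
- 15 is heated with 2-methylene-1,3-dioxolane in place of 16 to give the racemic spiro-dioxolane cycloadduct F7.
- DDQ in hot chlorobenzene, the conditions known for vinylchromone adducts, dehydrogenates it to the 7,8-dihydrochromone dioxolane F8.
- TsOH in toluene then opens the dioxolane with aromatisation to benzyl 2-{[5-heptyl-7-(2-hydroxyethoxy)-4-oxo-4H-chromen-2-yl]methyl}-4,6-dimethoxybenzoate F9.
- BBr3 as in step 11 cleaves the hydroxyethyl ether, the methyl ethers and the benzyl ester to give 21.

**Step 8.** Bromine–magnesium exchange on the electron-rich arene may be sluggish, the ortho-metalated ester may self-condense, and the reactive bromide may homocouple. The fallback reverses the polarity of the partners. It sets out from 7 (with 12 as the electrophile) and comes back at 15.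
- Zinc dust and LiCl in THF at 0 °C → rt insert into 7 to give {[5-(non-1-en-2-yl)-4-oxo-4H-pyran-2-yl]methyl}zinc bromide F10.
- F10 is coupled with aryl bromide 12 using Pd(OAc)2 and SPhos in THF at 50 °C to give 15.

**Further compounds**
F1 | step 9 | 1-(2-heptyl-4,6-dihydroxyphenyl)ethanone | CCCCCCCc1cc(O)cc(O)c1C(C)=O
F2 | step 9 | 1-(2-heptyl-6-hydroxy-4-methoxyphenyl)ethanone | CCCCCCCc1cc(OC)cc(O)c1C(C)=O
F3 | step 9 | ethyl 4-(2-heptyl-6-hydroxy-4-methoxyphenyl)-2,4-dioxobutanoate | CCCCCCCc1cc(OC)cc(O)c1C(=O)CC(=O)C(=O)OCC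
F4 | step 9 | ethyl 5-heptyl-7-methoxy-4-oxo-4H-chromene-2-carboxylate | CCCCCCCc1cc(OC)cc2oc(C(=O)OCC)cc(=O)c12
F5 | step 9 | 5-heptyl-2-(hydroxymethyl)-7-methoxy-4H-chromen-4-one | CCCCCCCc1cc(OC)cc2oc(CO)cc(=O)c12
F6 | step 9 | 2-(bromomethyl)-5-heptyl-7-methoxy-4H-chromen-4-one | CCCCCCCc1cc(OC)cc2oc(CBr)cc(=O)c12
F7 | step 10 | racemic spiro-dioxolane cycloadduct (7,7-ethylenedioxy analogue of 17, one enantiomer drawn) | CCCCCCCC1=C2C(=O)C=C(Cc3cc(OC)cc(OC)c3C(=O)OCc4ccccc4)O[C@H]2CC2(C1)OCCO2
F8 | step 10 | 7,8-dihydrochromone dioxolane (7,7-ethylenedioxy analogue of 18) | CCCCCCCC1=CC2(OCCO2)Cc2oc(Cc3cc(OC)cc(OC)c3C(=O)OCc4ccccc4)cc(=O)c21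
F9 | step 10 | benzyl 2-{[5-heptyl-7-(2-hydroxyethoxy)-4-oxo-4H-chromen-2-yl]methyl}-4,6-dimethoxybenzoate | CCCCCCCc1cc(OCCO)cc2oc(Cc3cc(OC)cc(OC)c3C(=O)OCc4ccccc4)cc(=O)c12
F10 | step 8 | {[5-(non-1-en-2-yl)-4-oxo-4H-pyran-2-yl]methyl}zinc bromide | CCCCCCCC(=C)c1coc(C[Zn]Br)cc1=O
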